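**Plan** (ring atoms: O1, C2 = ArCH beside the carbinol carbon, C3 = C(OH)CH3, C4 = CHCH3, C5 = the other ArCH)
- Retrosynthesis: remove the three O-benzyl groups; cut the C5–aryl bond (arylzinc + lactol-derived oxocarbenium ion); cut the ring bond C3–C4 (carbenoid C–H insertion of a diazo ester); cut the ester C5–O1 and the C2–aryl bond (aryl Grignard + O-benzyl lactaldehyde).
- Forward: (R)-lactate → aldehyde → aryl addition (C2/C3 unit) → α-diazopropanoate ester → closure of the five-membered ring as a γ-lactone (C5 at the acid oxidation level) → lactol → sulfone → second aryl group at C5 → debenzylation.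
- Enabling feature: with C5 as an ester carbonyl, O1–C5 is a tether that holds a carbenoid at C4 in a 1,5 relation to the C3–H bond. That bond is tertiary and activated by the C3 oxygen, so one insertion makes the C3–C4 bond, the ring and the fully substituted carbinol carbon.
- Stereochemistry: C3 from (R)-lactate, retained in the insertion; C2 by chelation-controlled addition; C4 in the insertion (methyl trans to the C3 methyl); C5 by inside attack of the arylzinc, cis to the C3 oxygen and the C4 methyl.

Key step: step 6

Remark: compounds 1, 4 and 7 and benzyl 2,2,2-trichloroacetimidate are taken as purchasable.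

Step 1
Reactants: 1 methyl (R)-lactate
Product: 2 methyl (R)-2-(benzyloxy)propanoate
Conditions: BnOC(=NH)CCl3, TfOH (cat.), cyclohexane/CH2Cl2, rt
Reagents that add atoms: benzyl 2,2,2-trichloroacetimidate, ClC(Cl)(Cl)C(=N)OCc1ccccc1
Why: Acid-catalysed O-benzylation with the trichloroacetimidate (imidate alkylation) needs no base, so the α-stereocentre of the lactate should stay intact.

Step 2
Reactants: 2 methyl (R)-2-(benzyloxy)propanoate
Product: 3 (R)-2-(benzyloxy)propanal
Conditions: i-Bu2AlH (1.1 equiv), Et2O, −78 °C; aq. potassium sodium tartrate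
Reagents that add atoms: none
Why: Low-temperature half-reduction of the ester stops at the aluminium hemiacetal, which should release the configurationally intact α-alkoxy aldehyde on work-up (used at once).

Step 3
Reactants: 3 (R)-2-(benzyloxy)propanal, 4 1-(benzyloxy)-4-bromo-2-methoxybenzene
Product: 6 (1R,2R)-2-(benzyloxy)-1-[4-(benzyloxy)-3-methoxyphenyl]propan-1-ol, via arylmagnesium bromide 5 (not isolated)
Conditions: 4, Mg, THF, rt; then 3, MgBr2·OEt2, CH2Cl2, −78 °C
Reagents that add atoms: none
Why: Chelation-controlled Grignard addition (Cram-chelate model): magnesium bridges the aldehyde and benzyloxy oxygens and the aryl group should enter from the face of the C–H bond, away from the methyl group, giving the (1R) carbinol syn to the (2R) ether.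

Step 4
Reactants: 6 (1R,2R)-2-(benzyloxy)-1-[4-(benzyloxy)-3-methoxyphenyl]propan-1-ol, 7 ethyl 2-methyl-3-oxobutanoate
Product: 8 (1R,2R)-2-(benzyloxy)-1-[4-(benzyloxy)-3-methoxyphenyl]propyl 2-methyl-3-oxobutanoate (epimers at the acyl α-carbon)
Conditions: 7 (3 equiv), DMAP (0.3 equiv), toluene, reflux (EtOH distilled off)
Reagents that add atoms: none
Why: DMAP-catalysed transesterification of a β-keto ester (through the acylketene) should acylate the hindered benzylic alcohol under neutral conditions without touching either stereocentre.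

Step 5
Reactants: 8 (1R,2R)-2-(benzyloxy)-1-[4-(benzyloxy)-3-methoxyphenyl]propyl 2-methyl-3-oxobutanoate
Product: 9 (1R,2R)-2-(benzyloxy)-1-[4-(benzyloxy)-3-methoxyphenyl]propyl 2-diazopropanoate
Conditions: 4-AcNHC6H4SO2N3, DBU, MeCN, 0 °C to rt
Reagents that add atoms: 4-acetamidobenzenesulfonyl azide, CC(=O)Nc1ccc(cc1)S(=O)(=O)N=[N+]=[N-]
Why: Regitz deacylative diazo transfer: the enolate of the α-methyl β-keto ester adds to the sulfonyl azide and the adduct fragments with transfer of the acetyl group to the sulfonamide nitrogen, which should leave the α-diazopropanoate.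

Step 6
Reactants: 9 (1R,2R)-2-(benzyloxy)-1-[4-(benzyloxy)-3-methoxyphenyl]propyl 2-diazopropanoate
Product: 10 (3R,4S,5R)-4-(benzyloxy)-5-[4-(benzyloxy)-3-methoxyphenyl]-3,4-dimethyloxolan-2-one
Conditions: Rh2(NHCOCH3)4 (dirhodium tetraacetamidate, 1 mol%), CH2Cl2, reflux, slow addition of 9
Reagents that add atoms: none
Why: Loss of N2 from 9 at the dirhodium catalyst gives an electrophilic rhodium carbenoid at C4, which should insert through a concerted three-centre hydride-transfer/C–C bond-forming transition state into the C3–H bond; that bond is tertiary, activated by the lone pairs of the benzyloxy oxygen, and held 1,5 to the carbenoid carbon by the ester linkage C5(=O)–O1–C2. The closest known reaction type is the dirhodium-carboxamidate-catalysed intramolecular C–H insertion of diazo esters next to an ether oxygen, which gives γ-butyrolactones. The ring closes as the five-membered lactone by 1,5-insertion; the benzylic C2–H bond would need a strained four-membered closure at a carbon deactivated by the acyloxy group, and the C3 methyl C–H bonds are primary and lead to a six-membered ring. C3 becomes the fully substituted carbinol carbon with retention, so its configuration and its syn relation to C2 are those fixed in steps 1–3, and at the new centre C4 the methyl group should take the face opposite the C3 methyl and the C2 aryl group, the less crowded arrangement in the product-like transition state. The step needs insertion to outrun 1,2-hydride shift of the α-methyl carbenoid (to the acrylate), addition to the electron-rich aryl ring and oxonium ylide formation at the benzyl ether; the weakly electrophilic carboxamidate-ligated carbenoid, the primary (least migration-prone) hydrogens of the methyl group, the doubly activated C3–H bond and slow addition are relied on for this.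

Step 7
Reactants: 10 (3R,4S,5R)-4-(benzyloxy)-5-[4-(benzyloxy)-3-methoxyphenyl]-3,4-dimethyloxolan-2-one
Product: 11 (3R,4S,5R)-4-(benzyloxy)-5-[4-(benzyloxy)-3-methoxyphenyl]-3,4-dimethyloxolan-2-ol (anomeric mixture)
Conditions: i-Bu2AlH (1.2 equiv), CH2Cl2, −78 °C; aq. potassium sodium tartrate
Reagents that add atoms: none
Why: Half-reduction of a γ-lactone at low temperature should stop at the lactol, with no ring stereocentre touched.

Step 8
Reactants: 11 (3R,4S,5R)-4-(benzyloxy)-5-[4-(benzyloxy)-3-methoxyphenyl]-3,4-dimethyloxolan-2-ol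
Product: 12 (3R,4S,5R)-2-(benzenesulfonyl)-4-(benzyloxy)-5-[4-(benzyloxy)-3-methoxyphenyl]-3,4-dimethyloxolane (anomeric mixture)
Conditions: PhSO2H, CaCl2, CH2Cl2, rt
Reagents that add atoms: benzenesulfinic acid, O=S(O)c1ccccc1
Why: Under the mild acidity of the sulfinic acid the lactol ionises and the oxocarbenium ion is trapped at sulfur (anomeric sulfone formation), which should give a stable precursor of the C5 cation.

Step 9
Reactants: 12 (3R,4S,5R)-2-(benzenesulfonyl)-4-(benzyloxy)-5-[4-(benzyloxy)-3-methoxyphenyl]-3,4-dimethyloxolane, 4 1-(benzyloxy)-4-bromo-2-methoxybenzene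
Product: 15 (2R,3S,4S,5S)-3-(benzyloxy)-2,5-bis[4-(benzyloxy)-3-methoxyphenyl]-3,4-dimethyloxolane, via aryllithium 13 (not isolated), via arylzinc bromide 14 (not isolated)
Conditions: 4, n-BuLi, THF, −78 °C; ZnBr2, THF, −78 °C to rt; then 12, THF, rt
Reagents that add atoms: none
Why: Bromine–lithium exchange and transmetalation give the arylzinc bromide, the zinc halide ionises the anomeric sulfone to the five-membered oxocarbenium ion and the arylzinc adds to it (organozinc substitution of an anomeric sulfone); inside attack on the envelope that holds the C3 benzyloxy group pseudo-axial and both methyl groups pseudo-equatorial, the conformer favoured when an alkoxy group stands 1,3 to the cationic carbon, should place the new aryl group cis to the C3 oxygen and the C4 methyl (4,5-cis, 2,5-trans).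

Step 10
Reactants: 15 (2R,3S,4S,5S)-3-(benzyloxy)-2,5-bis[4-(benzyloxy)-3-methoxyphenyl]-3,4-dimethyloxolane
Product: 16 (2R,3S,4S,5S)-2,5-bis(4-hydroxy-3-methoxyphenyl)-3,4-dimethyloxolan-3-ol
Conditions: H2 (1 atm), Pd/C, EtOAc/MeOH, rt
Reagents that add atoms: none
Why: Hydrogenolysis of the two aryl benzyl ethers and of the tertiary alkyl benzyl ether should free both phenols and the C3 hydroxyl, the ring C–O bonds being cleaved much more slowly under neutral conditions.

**Compound list**
1 | methyl (R)-lactate | C[C@@H](O)C(=O)OC | starting material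
2 | methyl (R)-2-(benzyloxy)propanoate | C[C@@H](OCc1ccccc1)C(=O)OC | intermediate
3 | (R)-2-(benzyloxy)propanal | C[C@@H](OCc1ccccc1)C=O | intermediate
4 | 1-(benzyloxy)-4-bromo-2-methoxybenzene | COc1cc(Br)ccc1OCc1ccccc1 | starting material
5 | [4-(benzyloxy)-3-methoxyphenyl]magnesium bromide | COc1cc([Mg]Br)ccc1OCc1ccccc1 | intermediate
6 | (1R,2R)-2-(benzyloxy)-1-[4-(benzyloxy)-3-methoxyphenyl]propan-1-ol | O[C@H](c1ccc(OCc2ccccc2)c(OC)c1)[C@@H](C)OCc1ccccc1 | intermediate
7 | ethyl 2-methyl-3-oxobutanoate | CCOC(=O)C(C)C(C)=O | starting material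
8 | (1R,2R)-2-(benzyloxy)-1-[4-(benzyloxy)-3-methoxyphenyl]propyl 2-methyl-3-oxobutanoate | CC(=O)C(C)C(=O)O[C@H](c1ccc(OCc2ccccc2)c(OC)c1)[C@@H](C)OCc1ccccc1 | intermediate
9 | (1R,2R)-2-(benzyloxy)-1-[4-(benzyloxy)-3-methoxyphenyl]propyl 2-diazopropanoate | CC(=[N+]=[N-])C(=O)O[C@H](c1ccc(OCc2ccccc2)c(OC)c1)[C@@H](C)OCc1ccccc1 | intermediate
10 | (3R,4S,5R)-4-(benzyloxy)-5-[4-(benzyloxy)-3-methoxyphenyl]-3,4-dimethyloxolan-2-one | O=C1O[C@H](c2ccc(OCc3ccccc3)c(OC)c2)[C@@](C)(OCc2ccccc2)[C@H]1C | intermediate
11 | (3R,4S,5R)-4-(benzyloxy)-5-[4-(benzyloxy)-3-methoxyphenyl]-3,4-dimethyloxolan-2-ol | OC1O[C@H](c2ccc(OCc3ccccc3)c(OC)c2)[C@@](C)(OCc2ccccc2)[C@H]1C | intermediate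
12 | (3R,4S,5R)-2-(benzenesulfonyl)-4-(benzyloxy)-5-[4-(benzyloxy)-3-methoxyphenyl]-3,4-dimethyloxolane | O=S(=O)(c1ccccc1)C1O[C@H](c2ccc(OCc3ccccc3)c(OC)c2)[C@@](C)(OCc2ccccc2)[C@H]1C | intermediate
13 | [4-(benzyloxy)-3-methoxyphenyl]lithium | COc1cc([Li])ccc1OCc1ccccc1 | intermediate
14 | [4-(benzyloxy)-3-methoxyphenyl]zinc bromide | COc1cc([Zn]Br)ccc1OCc1ccccc1 | intermediate
15 | (2R,3S,4S,5S)-3-(benzyloxy)-2,5-bis[4-(benzyloxy)-3-methoxyphenyl]-3,4-dimethyloxolane | COc1cc([C@H]2O[C@H](c3ccc(OCc4ccccc4)c(OC)c3)[C@@](C)(OCc3ccccc3)[C@H]2C)ccc1OCc1ccccc1 | intermediate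
16 | (2R,3S,4S,5S)-2,5-bis(4-hydroxy-3-methoxyphenyl)-3,4-dimethyloxolan-3-ol | COc1cc([C@H]2O[C@H](c3ccc(O)c(OC)c3)[C@@](C)(O)[C@H]2C)ccc1O | target

**Step count:** 10 steps in total; longest linear sequence 10 steps (1 to 16). Bromide 4 enters twice, in steps 3 and 9.

**Steps most likely to fail**

Step 6. What may go wrong: 1,2-hydride shift within the α-methyl carbenoid (giving the acrylate ester), or attack of the carbenoid on the electron-rich arene, outpaces C–H insertion. The fallback takes the methyl group off the carbenoid and adds it after ring closure. It sets out from alcohol 6 and returns at lactone 10. Acylation of 6 with bromoacetyl bromide and pyridine should give the bromoacetate F1. Treatment of F1 with N,N'-ditosylhydrazine and DBU should give the diazoacetate F2, whose carbenoid cannot undergo hydride shift. With Rh2(NHCOCH3)4 in refluxing CH2Cl2, F2 should insert into the same C3–H bond to give the lactone lacking the C4 methyl, F3. Methylation of the lithium enolate of F3 (LiN(i-Pr)2, THF, −78 °C; then MeI) should take place on the face opposite the C3 methyl and the C2 aryl group and so give the trans-dimethyl lactone 10; the enolate is kept cold so that benzyloxide is not eliminated from the β-carbon.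

Step 9. What may go wrong: the aryl nucleophile enters the oxocarbenium ion on the face trans to the C4 methyl (steric shielding by the methyl group overriding the directing effect of the axial benzyloxy group), or the cation loses a proton to the 2,3-dihydrofuran.

Step 3. What may go wrong: incomplete chelation control (anti diastereomer) or partial racemisation of the α-alkoxy aldehyde. The fallback sets the carbinol centre by hydride delivery to a ketone. It sets out from ester 2 and returns at alcohol 6. Ester 2 with MeNH(OMe)·HCl and i-PrMgCl should give the N-methoxy-N-methylamide F4. Grignard reagent 5, made from 4 and Mg as in step 3, then gives the aryl ketone F5 (Weinreb ketone synthesis), with no enolisable aldehyde involved. Reduction of F5 with the bulky Li(s-Bu)3BH in THF at −78 °C (Felkin–Anh control, benzyloxy group anti to the incoming hydride) should give the syn alcohol 6; a Corey–Bakshi–Shibata reduction with the (R)-configured oxazaborolidine and BH3·SMe2, the aryl group acting as the large substituent, is the reagent-controlled alternative.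

**Further compounds**
F1 | step 6 | (1R,2R)-2-(benzyloxy)-1-[4-(benzyloxy)-3-methoxyphenyl]propyl bromoacetate | BrCC(=O)O[C@H](c1ccc(OCc2ccccc2)c(OC)c1)[C@@H](C)OCc1ccccc1
F2 | step 6 | (1R,2R)-2-(benzyloxy)-1-[4-(benzyloxy)-3-methoxyphenyl]propyl diazoacetate | [N-]=[N+]=CC(=O)O[C@H](c1ccc(OCc2ccccc2)c(OC)c1)[C@@H](C)OCc1ccccc1
F3 | step 6 | (4S,5R)-4-(benzyloxy)-5-[4-(benzyloxy)-3-methoxyphenyl]-4-methyloxolan-2-one | O=C1O[C@H](c2ccc(OCc3ccccc3)c(OC)c2)[C@@](C)(OCc2ccccc2)C1
F4 | step 3 | (R)-2-(benzyloxy)-N-methoxy-N-methylpropanamide | C[C@@H](OCc1ccccc1)C(=O)N(C)OC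
F5 | step 3 | (R)-2-(benzyloxy)-1-[4-(benzyloxy)-3-methoxyphenyl]propan-1-one | C[C@@H](OCc1ccccc1)C(=O)c1ccc(OCc2ccccc2)c(OC)c1
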